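## The problem

Target 28 is a 2,4,6-trihydroxybenzophenone. Ring A, the phloroglucinol ring, carries the benzoyl group (ring B and the ketone carbon) at C-1 and a ten-carbon chain at C-3; C-5 is the only ring CH. The chain runs from benzylic C-1' through the carbinol C-2' and the methylidene-bearing C-3' to the trisubstituted C-6'=C-7' alkene. No ring has to be formed: the task is to place two different carbon substituents on a commodity arene and to build the chain with its single stereocentre, C-2' (R). No second stereocentre exists that could relay to C-2', so its configuration must come from a reagent, an auxiliary or a catalyst. Once set it must be protected from ionisation, since it is a secondary allylic carbinol. The free phenols ortho to the chain, the 1,1-disubstituted allylic alcohol and the trisubstituted alkene form an acid-labile array (cyclisation to chromans or dihydrobenzofurans, allylic transposition, addition to the alkenes). The diaryl ketone would not survive the organolithium reagents needed for the chain, so the benzoyl group must come late and the phenol protection must fall under mild conditions. A 2-substituted phloroglucinol triether has two equivalent ring CH positions, so the second ring substitution raises no regiochemical question. The feature that opens the key step is the position of C-2' between benzylic C-1' and alkenyl C-3': a CH bearing oxygen and two carbon groups that both migrate well from boron. It can therefore be a boron-bearing carbon, delivered as a one-carbon carbenoid, onto which C-1' and then C-3' shift from boron, after which C–B becomes C–O with retention.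

## Retrosynthesis

**28 to 27.** The three phenolic O–CH2OMe bonds are cut last, leading to the tris(methoxymethyl) ether 27. Methyl or benzyl ethers would need BBr3 or hydrogenolysis, which the alkenes do not tolerate, and silyl ethers do not direct ring metalation. The acetal ethers are what make both ring substitutions possible. The skeleton is not simplified, but every earlier step may now use strong base. The forward reaction must be a mild acetal cleavage that spares the allylic carbinol and both alkenes.

**27 to 23 and 24.** The bond from ring A C-1 to the ketone carbon is cut, giving alcohol 23 and the Weinreb amide 24. Acylating first and building the chain afterwards is excluded, because a diaryl ketone would not survive (dichloromethyl)lithium or an alkenyllithium. A Friedel–Crafts benzoylation of the free phenol would expose the chain to Lewis acid. The cut removes ring B and the carbonyl group. It asks that the one ring CH, flanked by two MOM ethers, be lithiated while the C-2' oxygen is carried as its lithium alkoxide.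

**23 to 22, then to 16 and 20.** The C-2'–O bond is traced to a C–B bond in allylic boronate 22. The C-2'–C-3' bond is then cut: 22 arises from α-chloro boronic ester 16 and alkenyllithium 20 by displacement of chloride through a boronate complex. The neighbouring way of cutting the same bond, addition of an alkenylmetal to an arylacetaldehyde, needs an external chiral catalyst and a labile aldehyde; here the configuration is inherited from 16. Reagent 20 comes from trisylhydrazone 18 of the terpene ketone 17 by a Shapiro reaction, which fixes the double bond at the methylidene position. The forward steps must invert C-2' cleanly and then oxidise with retention.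

**16 to 12 and 14.** This is the key disconnection. The C-1'–C-2' bond is cut: C-2' with its chlorine is traced to (dichloromethyl)lithium 14, made from dichloromethane 13, and the benzylic carbon is returned to the boron of benzylboronic ester 12. Against setting C-2' by reduction or by carbonyl addition, this cut needs no carbonyl group at C-2' or C-3' and uses one template, boron with its diol, for both C–C bonds and the C–O bond. Precursor 12 has no stereocentre in its carbon skeleton; its chirality lies only in the diol. The forward reaction must tell apart the two chlorides of the intermediate complex, for which the (R,R)-dicyclohexyl diol and ZnCl2 are relied on.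

**12 to 2 and 9; 9 to 3, 4 and 5; 2 to 1.** The bond from ring A C-3 to C-1' is cut by the same kind of 1,2-shift: aryllithium 10, from tris(MOM) ether 2, adds to the chloromethylboronic ester 9. A benzylic halide or Grignard route is set aside because 2,4,6-trialkoxybenzyl halides are too labile to metalate. Exchange of a pinacol ester for the chiral diol is thermodynamically unfavourable, so the diol is carried in 9 from the start. Reagent 9 is assembled from chloroiodomethane 3, triisopropyl borate 4 and diol 5; ether 2 comes from phloroglucinol 1.

## Roads not taken

**Alternative 1:** The cut goes through ring A itself. Three ring bonds form when the siloxycyclobutenone A3 is heated with the siloxyalkyne A2, which already carries the complete side chain, in a Danheiser benzannulation to give monophenol A1. The sequence is electrocyclic opening to a vinylketene, [2+2] addition to the alkyne, a second opening and a 6π closure.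
- Merits: the ring is built with full regiocontrol under neutral thermal conditions, no organolithium touches the side chain, and one ring oxygen emerges differentiated.
- Weak points for this target: the differentiation is of no use, because all three oxygens end free, and the nucleus that is built is a commodity. The key step does not address the stereocentre; it must be made in A2 by a separate asymmetric reaction, followed by the steps to a siloxyalkyne. The ketene intermediates are generated by heating next to two alkenes. A1 still lacks the benzoyl group, which silyl ethers cannot direct onto the ring, so an acylation under Friedel–Crafts or Fries conditions or a change of protecting groups must follow.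
- Comparison: in regiochemical certainty this road is at least equal to the chosen one, where symmetry does the same work, and it avoids cryogenic boron chemistry. The chosen plan sets against this a shorter sequence from a cheap arene and a key step that itself creates C-2'.

**Alternative 2:** The C-2'–C-3' bond is cut in the carbonyl sense. Alkenyl triflate A6, available from ketone 17, and arylacetaldehyde A5 are coupled with CrCl2 and catalytic NiCl2 in the presence of a chiral sulfonamide ligand (asymmetric Nozaki–Hiyama–Kishi reaction). The product is allylic alcohol A4, the same compound as 27.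
- Merits: this is the most convergent of the four plans. The organochromium reagent adds to aldehydes in the presence of ketones, so the benzoyl group can be in place beforehand, and the product is one deprotection from the target. In step count it is as short as the chosen route or shorter.
- Weak points: A5 is an arylacetaldehyde with two ortho alkoxy groups, a class that enolises, self-condenses and oxidises readily and would have to be made and used at once. The enantioselectivity of the coupling depends on the match of ligand, alkenyl partner and aldehyde and is least reliable for unbranched, enolisable aldehydes, so ligand screening is to be expected. The enantiomers of A4 cannot be separated by simple means, so any shortfall reaches the target. The reaction also needs a chromium salt with a stoichiometric reductant and a silyl chloride.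
- Comparison: against the shorter sequence the chosen plan sets stereocontrol by a covalently bound, recoverable diol with an established sense of induction, a diastereomeric intermediate (16) whose purity can be assessed and raised before C-3' is attached, and the absence of any enolisable carbonyl group next to C-1'.

**Alternative 3:** No skeletal bond is cut at the stereocentre. The C-2'–H bond is formed by reducing arylpyruvic acid A8 with a D-lactate dehydrogenase, NADH being recycled with formate and formate dehydrogenase, to give the (R)-aryllactic acid A7.
- Merits: such dehydrogenases typically reduce 3-aryl-2-oxopropanoates with essentially complete enantioselectivity, in water and with a cheap terminal reductant, and A7 can be purified as a salt. In enantiomeric purity at the carbinol stage this road would probably be better than the chosen one.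
- Weak points: the ring of A8 carries two ortho and one para MOM ether and is far larger than the substrates these enzymes are known to accept, so acceptance is open and screening or engineering may be needed. A8 must itself be made by a condensation and hydrolysis sequence that spares the MOM ethers. In A7 the future C-3' is a carboxyl carbon, so the methylidene and the homoprenyl chain must be added later by carbinol protection, acylation of a homoprenyl organometallic and carbonyl methylenation. These are four or five steps in which C-2' sits next to a ketone and can epimerise.
- Comparison: against the better initial selectivity the chosen plan sets that both C–C bonds at C-2' are formed directly at the final oxidation level, with no carbonyl group ever adjacent to the stereocentre, and in fewer steps.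

Key step: step 4

Assumption: the (R,R) diol 5 is taken to induce the (1S) configuration in 16, the sense established for boronic esters of (R,R)-configured C2-symmetric 1,2-diols; should the sense be opposite for 12, the (S,S) diol is used and nothing else changes.

## Route

Step 1
Reactants: 1 phloroglucinol (benzene-1,3,5-triol)
Product: 2 1,3,5-tris(methoxymethoxy)benzene
Conditions: NaH, MOMCl, DMF, 0 °C to rt
Reagents that add atoms: chloromethyl methyl ether (MOMCl), COCCl
Why: Williamson O-alkylation of the triphenoxide; the hard, readily ionising chloromethyl ether reacts at oxygen and not at ring carbon, and the three acetal ethers later direct both ring lithiations.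

Step 2
Reactants: 3 chloroiodomethane; 4 triisopropyl borate; 5 (1R,2R)-1,2-dicyclohexylethane-1,2-diol
Product: 9 (4R,5R)-2-(chloromethyl)-4,5-dicyclohexyl-1,3,2-dioxaborolane, via (chloromethyl)lithium 6 (not isolated), via lithium (chloromethyl)triisopropoxyborate 7 (not isolated), via diisopropyl (chloromethyl)boronate 8 (not isolated)
Conditions: 3, 4, n-BuLi, THF, −78 °C; HCl (Et2O), −78 °C to rt; then 5, rt
Reagents that add atoms: none
Why: Iodine–lithium exchange on 3 in the presence of 4 traps the unstable carbenoid 6 as borate 7 (the in-situ Matteson preparation of chloromethylboronic esters); HCl releases ester 8, whose isopropoxy groups are exchanged for the chelating 1,2-diol 5 (transesterification). No stereocentre is formed and the two carbinol centres of 5 are untouched.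

Step 3
Reactants: 2 1,3,5-tris(methoxymethoxy)benzene; 9 (4R,5R)-2-(chloromethyl)-4,5-dicyclohexyl-1,3,2-dioxaborolane
Product: 12 (4R,5R)-4,5-dicyclohexyl-2-[[2,4,6-tris(methoxymethoxy)phenyl]methyl]-1,3,2-dioxaborolane, via [2,4,6-tris(methoxymethoxy)phenyl]lithium 10 (not isolated), via lithium aryl(chloromethyl)boronate complex 11 (not isolated)
Conditions: n-BuLi, THF, 0 °C; then 9, −78 °C to rt
Reagents that add atoms: none
Why: Directed ortho-metalation between two MOM ethers gives 10, which adds to the boron of 9; in complex 11 the aryl group shifts from boron to carbon with loss of chloride (1,2-metalate rearrangement, the homologation of an organolithium with a chloromethylboronic ester), forming the bond from ring A to C-1'. No stereocentre is formed.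

Step 4
Reactants: 12 (4R,5R)-4,5-dicyclohexyl-2-[[2,4,6-tris(methoxymethoxy)phenyl]methyl]-1,3,2-dioxaborolane; 13 dichloromethane
Product: 16 (4R,5R)-2-[(1S)-1-chloro-2-[2,4,6-tris(methoxymethoxy)phenyl]ethyl]-4,5-dicyclohexyl-1,3,2-dioxaborolane, via (dichloromethyl)lithium 14 (not isolated), via lithium benzyl(dichloromethyl)boronate complex 15 (not isolated)
Conditions: 13, n-BuLi, THF, −100 °C; then 12; then ZnCl2 (excess), −100 °C to rt
Reagents that add atoms: none
Why: This is a Matteson asymmetric homologation. Deprotonation of 13 gives carbenoid 14, which adds to the trigonal boron of 12 to give complex 15; ZnCl2 then assists departure of one of the two diastereotopic chlorides while benzylic C-1' shifts from boron to carbon anti to it (stereospecific 1,2-metalate shift), so the C-1'–C-2' bond and the C-2' stereocentre arise in one event and no ring is closed. The closest known cases are the homologations of benzyl- and alkylboronic esters of C2-symmetric 1,2-diols and of pinanediol, as used for boronic acid analogues of phenylalanine. The stereocentre is controlled by the (R,R)-dicyclohexyl diol on boron: in the ZnCl2-bridged transition state one diol oxygen and the leaving chloride are tied together and the cyclohexyl groups leave only one chloride free to depart, which for the (R,R) diol should give the (1S) chloride (Cl > CH2Ar > B > H). The selectivity required is thus between the two chlorides of 15; it is secured by the C2 symmetry of the diol, which makes both faces of boron equivalent so that complex formation is not stereodetermining, and by ZnCl2, which also captures free chloride and so suppresses epimerisation of 16. The benzylic carbon migrates readily and no MOM oxygen is β to boron, so no elimination path is open; ZnCl2 is used in excess to allow for its coordination by the MOM oxygens.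

Step 5
Reactants: 17 6-methylhept-5-en-2-one
Product: 18 N'-[(2E)-6-methylhept-5-en-2-ylidene]-2,4,6-tri(propan-2-yl)benzenesulfonohydrazide
Conditions: 2,4,6-triisopropylbenzenesulfonohydrazide, HCl (cat.), MeOH, rt
Reagents that add atoms: 2,4,6-tri(propan-2-yl)benzenesulfonohydrazide, CC(C)c1cc(C(C)C)c(S(=O)(=O)NN)c(C(C)C)c1
Why: Acid-catalysed condensation of the ketone with the sulfonyl hydrazide gives the (E) hydrazone; the hindered triisopropylphenyl group prevents ortho-metalation of the sulfonyl arene in the next step and speeds the later loss of sulfinate.

Step 6
Reactants: 18 N'-[(2E)-6-methylhept-5-en-2-ylidene]-2,4,6-tri(propan-2-yl)benzenesulfonohydrazide; 16 (4R,5R)-2-[(1S)-1-chloro-2-[2,4,6-tris(methoxymethoxy)phenyl]ethyl]-4,5-dicyclohexyl-1,3,2-dioxaborolane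
Product: 22 (4R,5R)-4,5-dicyclohexyl-2-[(2R)-7-methyl-3-methylidene-1-[2,4,6-tris(methoxymethoxy)phenyl]oct-6-en-2-yl]-1,3,2-dioxaborolane, via dilithiated hydrazone 19 (not isolated), via (6-methylhepta-1,5-dien-2-yl)lithium 20 (not isolated), via lithium alkenyl(chloroalkyl)boronate complex 21 (not isolated)
Conditions: 18, n-BuLi (2 equiv), THF, −78 to 0 °C; then 16, −78 °C to rt
Reagents that add atoms: none
Why: Shapiro reaction: dianion 19, formed by deprotonation of the methyl group syn to the sulfonamide nitrogen, loses sulfinate and N2 to give the 2-lithio-1-alkene 20 with the double bond fixed at the methylidene position; 20 adds to the boron of 16 and in complex 21 the alkenyl group shifts to C-2' anti to chloride (second stage of the Matteson sequence), so the (1S) chloride should give the (2R) allylic boronate by inversion.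

Step 7
Reactants: 22 (4R,5R)-4,5-dicyclohexyl-2-[(2R)-7-methyl-3-methylidene-1-[2,4,6-tris(methoxymethoxy)phenyl]oct-6-en-2-yl]-1,3,2-dioxaborolane
Product: 23 (2R)-7-methyl-3-methylidene-1-[2,4,6-tris(methoxymethoxy)phenyl]oct-6-en-2-ol
Conditions: H2O2, NaOH, THF/H2O, 0 °C to rt
Reagents that add atoms: hydrogen peroxide, OO
Why: Oxidation of the C–B bond with alkaline hydrogen peroxide: hydroperoxide adds to boron and C-2' migrates to oxygen with retention, giving the (R) carbinol without allylic transposition and releasing diol 5 for reuse; isolated alkenes and MOM ethers are inert to these conditions.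

Step 8
Reactants: 23 (2R)-7-methyl-3-methylidene-1-[2,4,6-tris(methoxymethoxy)phenyl]oct-6-en-2-ol; 24 N-methoxy-N-methylbenzamide
Product: 27 [3-[(2R)-2-hydroxy-7-methyl-3-methylideneoct-6-enyl]-2,4,6-tris(methoxymethoxy)phenyl](phenyl)methanone, via C,O-dilithio derivative 25 (not isolated), via lithium hemiaminal adduct 26 (not isolated)
Conditions: n-BuLi (2.3 equiv), THF, −78 to 0 °C; then 24, −78 °C to rt; H2O
Reagents that add atoms: none
Why: The first equivalent of n-BuLi turns the hydroxyl into a lithium alkoxide, which protects C-2', and the second effects directed ortho-metalation at the only ring CH, flanked by two MOM ethers (25); acylation with the Weinreb amide stops at the chelated adduct 26, which gives the ketone only on work-up, so no tertiary alcohol forms. C-2' takes no part.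

Step 9
Reactants: 27 [3-[(2R)-2-hydroxy-7-methyl-3-methylideneoct-6-enyl]-2,4,6-tris(methoxymethoxy)phenyl](phenyl)methanone
Product: 28 [2,4,6-trihydroxy-3-[(2R)-2-hydroxy-7-methyl-3-methylideneoct-6-enyl]phenyl](phenyl)methanone
Conditions: HCl (1.25 M in MeOH), 0 °C to rt
Reagents that add atoms: none
Why: Acid-catalysed acetal exchange with methanol removes the three MOM groups as dimethoxymethane; the two ethers ortho to the carbonyl group are activated by hydrogen bonding to the ketone, and dilute acid at or below room temperature is chosen so that the allylic alcohol and the two alkenes are not protonated.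

## Compound list

1 | phloroglucinol (benzene-1,3,5-triol) | Oc1cc(O)cc(O)c1 | starting material
2 | 1,3,5-tris(methoxymethoxy)benzene | COCOc1cc(OCOC)cc(OCOC)c1 | intermediate
3 | chloroiodomethane | ClCI | starting material
4 | triisopropyl borate (tripropan-2-yl borate) | CC(C)OB(OC(C)C)OC(C)C | starting material
5 | (1R,2R)-1,2-dicyclohexylethane-1,2-diol | O[C@H](C1CCCCC1)[C@H](O)C1CCCCC1 | starting material
6 | (chloromethyl)lithium | [Li]CCl | intermediate
7 | lithium (chloromethyl)triisopropoxyborate | [Li+].ClC[B-](OC(C)C)(OC(C)C)OC(C)C | intermediate
8 | diisopropyl (chloromethyl)boronate | ClCB(OC(C)C)OC(C)C | intermediate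
9 | (4R,5R)-2-(chloromethyl)-4,5-dicyclohexyl-1,3,2-dioxaborolane | ClCB1O[C@H](C2CCCCC2)[C@@H](C2CCCCC2)O1 | intermediate
10 | [2,4,6-tris(methoxymethoxy)phenyl]lithium | [Li]c1c(OCOC)cc(OCOC)cc1OCOC | intermediate
11 | lithium (4R,5R)-2-(chloromethyl)-4,5-dicyclohexyl-2-[2,4,6-tris(methoxymethoxy)phenyl]-1,3,2-dioxaborolan-2-uide | [Li+].COCOc1cc(OCOC)c([B-]2(CCl)O[C@H](C3CCCCC3)[C@@H](C3CCCCC3)O2)c(OCOC)c1 | intermediate
12 | (4R,5R)-4,5-dicyclohexyl-2-[[2,4,6-tris(methoxymethoxy)phenyl]methyl]-1,3,2-dioxaborolane | COCOc1cc(OCOC)c(CB2O[C@H](C3CCCCC3)[C@@H](C3CCCCC3)O2)c(OCOC)c1 | intermediate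
13 | dichloromethane | ClCCl | starting material
14 | (dichloromethyl)lithium | [Li]C(Cl)Cl | intermediate
15 | lithium (4R,5R)-4,5-dicyclohexyl-2-(dichloromethyl)-2-[[2,4,6-tris(methoxymethoxy)phenyl]methyl]-1,3,2-dioxaborolan-2-uide | [Li+].COCOc1cc(OCOC)c(C[B-]2(C(Cl)Cl)O[C@H](C3CCCCC3)[C@@H](C3CCCCC3)O2)c(OCOC)c1 | intermediate
16 | (4R,5R)-2-[(1S)-1-chloro-2-[2,4,6-tris(methoxymethoxy)phenyl]ethyl]-4,5-dicyclohexyl-1,3,2-dioxaborolane | COCOc1cc(OCOC)c(C[C@@H](Cl)B2O[C@H](C3CCCCC3)[C@@H](C3CCCCC3)O2)c(OCOC)c1 | intermediate
17 | 6-methylhept-5-en-2-one | CC(=O)CCC=C(C)C | starting material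
18 | N'-[(2E)-6-methylhept-5-en-2-ylidene]-2,4,6-tri(propan-2-yl)benzenesulfonohydrazide | C/C(CCC=C(C)C)=N\NS(=O)(=O)c1c(C(C)C)cc(C(C)C)cc1C(C)C | intermediate
19 | N,C-dilithio derivative of 18 (lithium on the sulfonamide nitrogen and on the C-1 methyl carbon) | [Li]C/C(CCC=C(C)C)=N\N([Li])S(=O)(=O)c1c(C(C)C)cc(C(C)C)cc1C(C)C | intermediate
20 | (6-methylhepta-1,5-dien-2-yl)lithium | [Li]C(=C)CCC=C(C)C | intermediate
21 | lithium (4R,5R)-2-[(1S)-1-chloro-2-[2,4,6-tris(methoxymethoxy)phenyl]ethyl]-4,5-dicyclohexyl-2-(6-methylhepta-1,5-dien-2-yl)-1,3,2-dioxaborolan-2-uide | [Li+].C=C(CCC=C(C)C)[B-]1([C@H](Cl)Cc2c(OCOC)cc(OCOC)cc2OCOC)O[C@H](C2CCCCC2)[C@@H](C2CCCCC2)O1 | intermediate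
22 | (4R,5R)-4,5-dicyclohexyl-2-[(2R)-7-methyl-3-methylidene-1-[2,4,6-tris(methoxymethoxy)phenyl]oct-6-en-2-yl]-1,3,2-dioxaborolane | C=C(CCC=C(C)C)[C@@H](Cc1c(OCOC)cc(OCOC)cc1OCOC)B1O[C@H](C2CCCCC2)[C@@H](C2CCCCC2)O1 | intermediate
23 | (2R)-7-methyl-3-methylidene-1-[2,4,6-tris(methoxymethoxy)phenyl]oct-6-en-2-ol | C=C(CCC=C(C)C)[C@H](O)Cc1c(OCOC)cc(OCOC)cc1OCOC | intermediate
24 | N-methoxy-N-methylbenzamide | CON(C)C(=O)c1ccccc1 | starting material
25 | lithium (2R)-1-[3-lithio-2,4,6-tris(methoxymethoxy)phenyl]-7-methyl-3-methylideneoct-6-en-2-olate | C=C(CCC=C(C)C)[C@H](O[Li])Cc1c(OCOC)cc(OCOC)c([Li])c1OCOC | intermediate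
26 | dilithium salt of the adduct of 25 and 24: lithium (2R)-1-[3-[lithiooxy[methoxy(methyl)amino](phenyl)methyl]-2,4,6-tris(methoxymethoxy)phenyl]-7-methyl-3-methylideneoct-6-en-2-olate (both epimers at the aminal carbon) | C=C(CCC=C(C)C)[C@H](O[Li])Cc1c(OCOC)cc(OCOC)c(C(O[Li])(N(C)OC)c2ccccc2)c1OCOC | intermediate
27 | [3-[(2R)-2-hydroxy-7-methyl-3-methylideneoct-6-enyl]-2,4,6-tris(methoxymethoxy)phenyl](phenyl)methanone | C=C(CCC=C(C)C)[C@H](O)Cc1c(OCOC)cc(OCOC)c(C(=O)c2ccccc2)c1OCOC | intermediate
28 | [2,4,6-trihydroxy-3-[(2R)-2-hydroxy-7-methyl-3-methylideneoct-6-enyl]phenyl](phenyl)methanone | C=C(CCC=C(C)C)[C@H](O)Cc1c(O)cc(O)c(C(=O)c2ccccc2)c1O | target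

## Step count and least certain steps

Total: 9 steps. Longest linear sequence: 7 steps (steps 1, 3, 4, 6, 7, 8, 9 from phloroglucinol 1; the same length through step 2 from diol 5).

**Step 4 (key step).** The most likely failure is erosion of stereocontrol. The MOM oxygens can compete with the diol oxygen and the chloride for ZnCl2, so the organised migration is slowed and chloride exchange has time to epimerise C-2'. The fallback resets the stereocentre at the carbinol stage by oxidation and catalyst-controlled reduction. It sets out from 23, carried through steps 6 and 7 at whatever enantiomeric purity the homologation delivers. Dess–Martin oxidation should give the enone 7-methyl-3-methylidene-1-[2,4,6-tris(methoxymethoxy)phenyl]oct-6-en-2-one F1. Corey–Bakshi–Shibata reduction of F1 with catecholborane and the (S) catalyst, (3aS)-1-methyl-3,3-diphenyltetrahydro-1H,3H-pyrrolo[1,2-c][1,3,2]oxazaborole, at low temperature should then return 23 as the (R) alcohol. The assignment takes the alkenyl group as the larger ketone substituent on the usual model; the (R) catalyst is taken if the sense is opposite.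

**Step 3.** The most likely failure is incomplete formation of the boronate complex. Aryllithium 10 is flanked by two MOM ethers and 9 carries a bulky diol, so proton transfer or attack at the diol may compete; the electron-rich benzylboronate may also lose boron by protonolysis on work-up. The fallback reverses the order in which the two carbon groups reach boron. It sets out from 10: quenching with B(OiPr)3 should give dipropan-2-yl [2,4,6-tris(methoxymethoxy)phenyl]boronate F2, and exchange with diol 5 should give (4R,5R)-4,5-dicyclohexyl-2-[2,4,6-tris(methoxymethoxy)phenyl]-1,3,2-dioxaborolane F3. Insertion of the small carbenoid 6, generated from 3 and n-BuLi in the presence of F3, passes through the same complex 11 and comes back to the route at 12.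

**Step 6.** The most likely failure is loss of material or of configuration before the 1,2-shift. The alkenyllithium is formed in a medium that contains lithium sulfinate and may act as a base on 16 (dehydrochlorination towards a styrenyl boronate). The lithium boronate complex may also rearrange slowly, which gives chloride time to epimerise 16, and the allylic boronate may undergo a 1,3-boron shift if warmed too long. The fallback delivers the alkenyl group as a Grignard reagent, the class of nucleophile for which this displacement is best established and whose magnesium halide assists the shift. It sets out from 20: quenching with 1,2-dibromoethane should give 2-bromo-6-methylhepta-1,5-diene F4, which is purified and converted with Mg in THF into bromo(6-methylhepta-1,5-dien-2-yl)magnesium F5. Addition of F5 to 16 and warming comes back to the route at 22.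

**Step 8.** The most likely failure is incomplete or misdirected metalation of the lithium alkoxide (aggregation, competing allylic or benzylic deprotonation). The hindered aryllithium may also act as a base on amide 24, with loss of formaldehyde from the N-methoxy group, instead of adding. The fallback protects the carbinol and uses a smaller electrophile. It sets out from 23:
- Silylation with TBSCl and imidazole should give tert-butyl(dimethyl)[(2R)-7-methyl-3-methylidene-1-[2,4,6-tris(methoxymethoxy)phenyl]oct-6-en-2-yl]oxysilane F6.
- n-BuLi should give [3-[(2R)-2-[tert-butyl(dimethyl)silyl]oxy-7-methyl-3-methylideneoct-6-enyl]-2,4,6-tris(methoxymethoxy)phenyl]lithium F7.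
- Benzaldehyde should give [3-[(2R)-2-[tert-butyl(dimethyl)silyl]oxy-7-methyl-3-methylideneoct-6-enyl]-2,4,6-tris(methoxymethoxy)phenyl](phenyl)methanol F8 as a mixture of carbinol epimers.
- Dess–Martin oxidation should give [3-[(2R)-2-[tert-butyl(dimethyl)silyl]oxy-7-methyl-3-methylideneoct-6-enyl]-2,4,6-tris(methoxymethoxy)phenyl](phenyl)methanone F9.
- TBAF comes back to the route at 27.

**Step 9.** The most likely failure is acid-induced cyclisation of a liberated ortho phenol onto one of the alkenes, or solvolysis at allylic C-2', before the slowest MOM ether has gone. That is the one at C-4, which has no carbonyl neighbour. The fallback exchanges the acetals for silyl ethers without Brønsted acid and then removes silicon with fluoride. It sets out from 27: TESOTf and 2,2'-bipyridyl in CH2Cl2 should convert each aryl MOM ether into a triethylsilyl ether and silylate the carbinol, giving [3-[(2R)-7-methyl-3-methylidene-2-(triethylsilyloxy)oct-6-enyl]-2,4,6-tris(triethylsilyloxy)phenyl](phenyl)methanone F10. TBAF buffered with acetic acid then comes back to the route at 28.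

## Further compounds

F1 | step 4 | 7-methyl-3-methylidene-1-[2,4,6-tris(methoxymethoxy)phenyl]oct-6-en-2-one | C=C(CCC=C(C)C)C(=O)Cc1c(OCOC)cc(OCOC)cc1OCOC
F2 | step 3 | dipropan-2-yl [2,4,6-tris(methoxymethoxy)phenyl]boronate | COCOc1cc(OCOC)c(B(OC(C)C)OC(C)C)c(OCOC)c1
F3 | step 3 | (4R,5R)-4,5-dicyclohexyl-2-[2,4,6-tris(methoxymethoxy)phenyl]-1,3,2-dioxaborolane | COCOc1cc(OCOC)c(B2O[C@H](C3CCCCC3)[C@@H](C3CCCCC3)O2)c(OCOC)c1
F4 | step 6 | 2-bromo-6-methylhepta-1,5-diene | C=C(Br)CCC=C(C)C
F5 | step 6 | bromo(6-methylhepta-1,5-dien-2-yl)magnesium | C=C([Mg]Br)CCC=C(C)C
F6 | step 8 | tert-butyl(dimethyl)[(2R)-7-methyl-3-methylidene-1-[2,4,6-tris(methoxymethoxy)phenyl]oct-6-en-2-yl]oxysilane | C=C(CCC=C(C)C)[C@H](O[Si](C)(C)C(C)(C)C)Cc1c(OCOC)cc(OCOC)cc1OCOC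
F7 | step 8 | [3-[(2R)-2-[tert-butyl(dimethyl)silyl]oxy-7-methyl-3-methylideneoct-6-enyl]-2,4,6-tris(methoxymethoxy)phenyl]lithium | C=C(CCC=C(C)C)[C@H](O[Si](C)(C)C(C)(C)C)Cc1c(OCOC)cc(OCOC)c([Li])c1OCOC
F8 | step 8 | [3-[(2R)-2-[tert-butyl(dimethyl)silyl]oxy-7-methyl-3-methylideneoct-6-enyl]-2,4,6-tris(methoxymethoxy)phenyl](phenyl)methanol (both carbinol epimers) | C=C(CCC=C(C)C)[C@H](O[Si](C)(C)C(C)(C)C)Cc1c(OCOC)cc(OCOC)c(C(O)c2ccccc2)c1OCOC
F9 | step 8 | [3-[(2R)-2-[tert-butyl(dimethyl)silyl]oxy-7-methyl-3-methylideneoct-6-enyl]-2,4,6-tris(methoxymethoxy)phenyl](phenyl)methanone | C=C(CCC=C(C)C)[C@H](O[Si](C)(C)C(C)(C)C)Cc1c(OCOC)cc(OCOC)c(C(=O)c2ccccc2)c1OCOC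
F10 | step 9 | [3-[(2R)-7-methyl-3-methylidene-2-(triethylsilyloxy)oct-6-enyl]-2,4,6-tris(triethylsilyloxy)phenyl](phenyl)methanone | C=C(CCC=C(C)C)[C@H](O[Si](CC)(CC)CC)Cc1c(O[Si](CC)(CC)CC)cc(O[Si](CC)(CC)CC)c(C(=O)c2ccccc2)c1O[Si](CC)(CC)CC
A1 | alternative 1 | 2-[(2R)-2-[tert-butyl(dimethyl)silyl]oxy-7-methyl-3-methylideneoct-6-enyl]-3,5-bis[tri(propan-2-yl)silyloxy]phenol | Oc1cc(O[Si](C(C)C)(C(C)C)C(C)C)cc(O[Si](C(C)C)(C(C)C)C(C)C)c1C[C@@H](O[Si](C)(C)C(C)(C)C)C(=C)CCC=C(C)C
A2 | alternative 1 | tert-butyl(dimethyl)[(4R)-9-methyl-5-methylidene-1-[tri(propan-2-yl)silyloxy]dec-8-en-1-yn-4-yl]oxysilane | CC(C)[Si](C(C)C)(C(C)C)OC#CC[C@@H](O[Si](C)(C)C(C)(C)C)C(=C)CCC=C(C)C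
A3 | alternative 1 | 3-[tri(propan-2-yl)silyloxy]cyclobut-2-en-1-one | O=C1C=C(O[Si](C(C)C)(C(C)C)C(C)C)C1
A4 | alternative 2 | [3-[(2R)-2-hydroxy-7-methyl-3-methylideneoct-6-enyl]-2,4,6-tris(methoxymethoxy)phenyl](phenyl)methanone | COCOc1cc(OCOC)c(C(=O)c2ccccc2)c(OCOC)c1C[C@@H](O)C(=C)CCC=C(C)C
A5 | alternative 2 | 2-[3-benzoyl-2,4,6-tris(methoxymethoxy)phenyl]acetaldehyde | COCOc1cc(OCOC)c(C(=O)c2ccccc2)c(OCOC)c1CC=O
A6 | alternative 2 | 6-methylhepta-1,5-dien-2-yl trifluoromethanesulfonate | C=C(CCC=C(C)C)OS(=O)(=O)C(F)(F)F
A7 | alternative 3 | (2R)-2-hydroxy-3-[2,4,6-tris(methoxymethoxy)phenyl]propanoic acid | COCOc1cc(OCOC)c(C[C@@H](O)C(=O)O)c(OCOC)c1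
A8 | alternative 3 | 2-oxo-3-[2,4,6-tris(methoxymethoxy)phenyl]propanoic acid | COCOc1cc(OCOC)c(CC(=O)C(=O)O)c(OCOC)c1
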